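Overview. The plan rests on C2 of the pyran ring (O1–C2–C3–C4–C4a–C8a, fused to the benzene ring C4a–C8a). C2 carries O1, a methyl group and two CH2CH2 arms (C3–C4 and C1'–C2'). With C1'–C2' drawn as a vinyl group, C2 is the fully substituted end of the allyl unit C2–C1'–C2'.
Last disconnection, C2'–C3': B-alkyl Suzuki coupling of the (2S)-2-vinylchroman with an E-alkenyl iodide that already holds the C3'=C4' geometry, the C7'=C8' alkene and the ester (three steps from 4-pentyn-1-ol). One basic hydrolysis then frees phenol and acid.
Key disconnection, O1–C2: enantioselective intramolecular Tsuji–Trost O-allylation of an E allylic methyl carbonate tethered to the free phenol. The benzene ring is bought and the pyran ring is the only ring formed.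
The carbonate comes from 2-methylhydroquinone by mono-silylation, ortho-formylation, extension to the methyl ketone and Horner–Wadsworth–Emmons olefination. The phenol that becomes O1 is held as a pivalate from the aldehyde to the hydride reduction, because a free phenoxide would add to the enoate (oxa-Michael) and give a racemic chroman.

Key step: step 9

Assumption: the ligand enantiomer that furnishes the (2S) product is the one used in step 9, but the sense of induction under Curtin–Hammett selection cannot be read safely from a model, so the configuration of the first sample of the vinylchroman is checked; both enantiomers of the ligand are equally available.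

Step 1
Reactants: 1 2-methylhydroquinone
Product: 2 4-[(tert-butyldimethylsilyl)oxy]-2-methylphenol
Conditions: TBSCl (1.0 equiv, slow addition), imidazole, DMF, 0 °C → rt
Reagents that add atoms: tert-butyldimethylsilyl chloride, CC(C)(C)[Si](C)(C)Cl
Why: Imidazole-mediated O-silylation is faster at the C4 hydroxyl, which has two ortho hydrogens and is slightly more acidic, than at the hydroxyl next to the methyl group, and the minor regioisomer and the bis-silyl ether are removed by chromatography.

Step 2
Reactants: 2 4-[(tert-butyldimethylsilyl)oxy]-2-methylphenol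
Product: 3 5-[(tert-butyldimethylsilyl)oxy]-2-hydroxy-3-methylbenzaldehyde
Conditions: MgCl2 (anhydrous), Et3N, (CH2O)n, MeCN, reflux; then 1 M HCl
Reagents that add atoms: paraformaldehyde (as formaldehyde), C=O
Why: In the Casnati–Skattebøl ortho-formylation magnesium delivers formaldehyde to the carbon ortho to the phenol oxygen and a second formaldehyde takes up hydride; one ortho carbon bears the methyl group, so only the other can react, and the amine medium leaves the aryl silyl ether alone.

Step 3
Reactants: 3 5-[(tert-butyldimethylsilyl)oxy]-2-hydroxy-3-methylbenzaldehyde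
Product: 4 4-[(tert-butyldimethylsilyl)oxy]-2-formyl-6-methylphenyl pivalate
Conditions: PivCl, Et3N, DMAP (cat.), CH2Cl2, 0 °C → rt
Reagents that add atoms: pivaloyl chloride, CC(C)(C)C(=O)Cl
Why: DMAP-catalysed O-acylation masks the future O1, so that no phenoxide can close onto the enoate of step 6 by oxa-Michael addition, and the bulky pivalate between two ortho substituents resists the stabilised carbanions of steps 4 and 6.

Step 4
Reactants: 4 4-[(tert-butyldimethylsilyl)oxy]-2-formyl-6-methylphenyl pivalate; 5 1-(triphenylphosphoranylidene)propan-2-one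
Product: 6 4-[(tert-butyldimethylsilyl)oxy]-2-methyl-6-[(1E)-3-oxobut-1-en-1-yl]phenyl pivalate
Conditions: 5 (1.3 equiv), toluene, 80 °C
Reagents that add atoms: 1-(triphenylphosphoranylidene)propan-2-one (5), CC(=O)C=P(c1ccccc1)(c1ccccc1)c1ccccc1
Why: The Wittig olefination of an aromatic aldehyde with a ketone-stabilised ylide is reliable and E-selective, and the ylide is too weak a base and nucleophile to touch the pivalate or the silyl ether.

Step 5
Reactants: 6 4-[(tert-butyldimethylsilyl)oxy]-2-methyl-6-[(1E)-3-oxobut-1-en-1-yl]phenyl pivalate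
Product: 7 4-[(tert-butyldimethylsilyl)oxy]-2-methyl-6-(3-oxobutyl)phenyl pivalate
Conditions: H2 (1 atm), 10% Pd/C, EtOAc, rt
Reagents that add atoms: none
Why: Heterogeneous catalytic hydrogenation saturates the conjugated C=C far faster than the ketone or the arene, and with the phenol acylated the product cannot collapse to a cyclic hemiketal.

Step 6
Reactants: 7 4-[(tert-butyldimethylsilyl)oxy]-2-methyl-6-(3-oxobutyl)phenyl pivalate; 8 triethyl phosphonoacetate
Product: 9 ethyl (2E)-5-{5-[(tert-butyldimethylsilyl)oxy]-3-methyl-2-(pivaloyloxy)phenyl}-3-methylpent-2-enoate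
Conditions: 8, NaH, THF, 0 °C → rt; Z isomer removed by chromatography
Reagents that add atoms: triethyl phosphonoacetate (8), CCOC(=O)CP(=O)(OCC)OCC
Why: The Horner–Wadsworth–Emmons olefination of a methyl ketone favours the enoate with the larger CH2CH2Ar arm trans to the ester, and the minor Z ester, which would spoil the stereochemical course of step 9, is separated at this stage.

Step 7
Reactants: 9 ethyl (2E)-5-{5-[(tert-butyldimethylsilyl)oxy]-3-methyl-2-(pivaloyloxy)phenyl}-3-methylpent-2-enoate
Product: 10 4-[(tert-butyldimethylsilyl)oxy]-2-[(3E)-5-hydroxy-3-methylpent-3-en-1-yl]-6-methylphenol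
Conditions: iBu2AlH (5 equiv), CH2Cl2, −78 → 0 °C; aq. potassium sodium tartrate
Reagents that add atoms: none
Why: The 1,2-reduction with iBu2AlH takes the enoate to the allylic alcohol without touching the alkene geometry and cleaves the aryl pivalate reductively in the same operation, while the aryl silyl ether is inert at this temperature.

Step 8
Reactants: 10 4-[(tert-butyldimethylsilyl)oxy]-2-[(3E)-5-hydroxy-3-methylpent-3-en-1-yl]-6-methylphenol
Product: 11 (2E)-5-{5-[(tert-butyldimethylsilyl)oxy]-2-hydroxy-3-methylphenyl}-3-methylpent-2-en-1-yl methyl carbonate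
Conditions: ClCO2Me (1.05 equiv), pyridine, CH2Cl2, −20 → 0 °C
Reagents that add atoms: methyl chloroformate, COC(=O)Cl
Why: In this chemoselective alkoxycarbonylation through the N-acylpyridinium salt the weak base leaves the phenol protonated, and the open primary allylic alcohol is much the better nucleophile than a phenol flanked by two ortho alkyl groups, so one equivalent of chloroformate should end up on the alcohol.

Step 9
Reactants: 11 (2E)-5-{5-[(tert-butyldimethylsilyl)oxy]-2-hydroxy-3-methylphenyl}-3-methylpent-2-en-1-yl methyl carbonate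
Product: 12 (2S)-6-[(tert-butyldimethylsilyl)oxy]-2-ethenyl-2,8-dimethylchroman
Conditions: Pd2(dba)3·CHCl3 (2 mol %), trans-N,N'-(cyclohexane-1,2-diyl)bis[2-(diphenylphosphanyl)benzamide] (6 mol %; ligand enantiomer chosen for (2S)-12), AcOH (1 equiv), CH2Cl2 (0.05 M, degassed), rt
Reagents that add atoms: none
Why: The zerovalent palladium–diphosphine complex binds the alkene of 11 anti to the carbonate and ionises it, with loss of CO2 and of methoxide that AcOH buffers, to a cationic η3-allyl complex over C2–C1'–C2' in which the E geometry holds the CH2CH2Ar arm syn and the methyl group anti. The phenol oxygen then attacks C2 on the face opposite to palladium, which is the intramolecular asymmetric Tsuji–Trost O-allylation known for phenols tethered to trisubstituted allyl carbonates and giving 2-methyl-2-vinylchromans. The pyran ring closes in the 6-exo mode with C1'=C2' left outside the ring as the vinyl group, whereas attack at C2' would need an eight-membered ring, so the tether secures the branched regiochemistry. C2 is set by the ligand: the two diastereomeric allyl complexes exchange the palladium-bearing face through an η1 form bound at the CH2 terminus C2', which leaves the syn and anti places at C2 as they are, and the chiral pocket lets one of them close faster (Curtin–Hammett selection), AcOH keeping the phenol protonated so that the exchange stays ahead of ring closure. The step needs enantioface selectivity, for which the single E geometry secured in step 6 is the precondition because a Z alkene would swap methyl and arm on the allyl unit, and it needs O- over C-alkylation, which the substrate secures because both ortho positions and the para position of the phenol are substituted.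

Step 10
Reactants: 13 4-pentyn-1-ol
Product: 15 (4E)-5-iodo-4-methylpent-4-en-1-ol, via alkenylalane 14 (not isolated)
Conditions: Me3Al (3 equiv), Cp2ZrCl2 (0.25 equiv), CH2Cl2, 0 °C → rt; then I2, THF, −30 → 0 °C; aq. K2CO3
Reagents that add atoms: trimethylaluminium, C[Al](C)C; iodine, II
Why: The zirconium-catalysed Negishi carboalumination adds CH3 and Al syn across the terminal alkyne with aluminium on the terminal carbon, and iodinolysis of the C–Al bond goes with retention, which fixes the E geometry of the later C3'=C4' alkene.

Step 11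
Reactants: 15 (4E)-5-iodo-4-methylpent-4-en-1-ol
Product: 16 (4E)-5-iodo-4-methylpent-4-enal
Conditions: Dess–Martin periodinane, CH2Cl2, 0 °C → rt
Reagents that add atoms: none
Why: The Dess–Martin oxidation stops cleanly at the aldehyde under near-neutral conditions and leaves the alkenyl iodide and its geometry untouched.

Step 12
Reactants: 16 (4E)-5-iodo-4-methylpent-4-enal; 17 ethyl 2-(triphenylphosphoranylidene)propanoate
Product: 18 ethyl (2E,6E)-7-iodo-2,6-dimethylhepta-2,6-dienoate
Conditions: 17 (1.2 equiv), CH2Cl2, rt
Reagents that add atoms: ethyl 2-(triphenylphosphoranylidene)propanoate (17), CCOC(=O)C(C)=P(c1ccccc1)(c1ccccc1)c1ccccc1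
Why: The Wittig olefination of an unbranched aldehyde with the α-methyl ester-stabilised ylide gives the E 2-methylenoate (later C7'=C8') with the chain trans to the ester.

Step 13
Reactants: 12 (2S)-6-[(tert-butyldimethylsilyl)oxy]-2-ethenyl-2,8-dimethylchroman; 18 ethyl (2E,6E)-7-iodo-2,6-dimethylhepta-2,6-dienoate
Product: 20 ethyl (2E,6E)-9-{(2R)-6-[(tert-butyldimethylsilyl)oxy]-2,8-dimethylchroman-2-yl}-2,6-dimethylnona-2,6-dienoate, via B-alkyl-9-BBN borane 19 (not isolated)
Conditions: 9-BBN-H (1.5 equiv), THF, 0 °C → rt; then 3 M aq. K3PO4 (destroys excess B–H), 18, PdCl2(dppf)·CH2Cl2 (5 mol %), DMF, rt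
Reagents that add atoms: 9-borabicyclo[3.3.1]nonane, B1C2CCCC1CCC2 (its boron cage stays only in 19); alkenyl iodide 18, I/C=C(\C)CC/C=C(\C)C(=O)OCC
Why: Anti-Markovnikov hydroboration of the only alkene of 12 puts boron on C2', and the B-alkyl Suzuki–Miyaura coupling forms C2'–C3' with retention of the E geometry of the iodide, leaves C2 untouched (the descriptor changes to R only by priority) and uses K3PO4 at room temperature, which is mild toward the ester and the aryl silyl ether.

Step 14
Reactants: 20 ethyl (2E,6E)-9-{(2R)-6-[(tert-butyldimethylsilyl)oxy]-2,8-dimethylchroman-2-yl}-2,6-dimethylnona-2,6-dienoate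
Product: 21 (2E,6E)-9-[(2R)-6-hydroxy-2,8-dimethylchroman-2-yl]-2,6-dimethylnona-2,6-dienoic acid (CNP0176653.1)
Conditions: LiOH·H2O (excess), THF/MeOH/H2O (degassed, Ar), 40 °C; then 1 M HCl, 0 °C
Reagents that add atoms: lithium hydroxide (its oxygen ends in the carboxyl group), [Li+].[OH-]
Why: Saponification of the ethyl ester and hydroxide attack at silicon of the unhindered aryl silyl ether, whose phenoxide is a good leaving group, run together under the same conditions, neither touches C2 or the alkenes, and exclusion of air protects the chromanolate from oxidation.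

Compound list
1 | 2-methylhydroquinone | Cc1cc(O)ccc1O | starting material
2 | 4-[(tert-butyldimethylsilyl)oxy]-2-methylphenol | Cc1cc(O[Si](C)(C)C(C)(C)C)ccc1O | intermediate
3 | 5-[(tert-butyldimethylsilyl)oxy]-2-hydroxy-3-methylbenzaldehyde | Cc1cc(O[Si](C)(C)C(C)(C)C)cc(C=O)c1O | intermediate
4 | 4-[(tert-butyldimethylsilyl)oxy]-2-formyl-6-methylphenyl pivalate | Cc1cc(O[Si](C)(C)C(C)(C)C)cc(C=O)c1OC(=O)C(C)(C)C | intermediate
5 | 1-(triphenylphosphoranylidene)propan-2-one | CC(=O)C=P(c1ccccc1)(c1ccccc1)c1ccccc1 | starting material
6 | 4-[(tert-butyldimethylsilyl)oxy]-2-methyl-6-[(1E)-3-oxobut-1-en-1-yl]phenyl pivalate | CC(=O)/C=C/c1cc(O[Si](C)(C)C(C)(C)C)cc(C)c1OC(=O)C(C)(C)C | intermediate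
7 | 4-[(tert-butyldimethylsilyl)oxy]-2-methyl-6-(3-oxobutyl)phenyl pivalate | CC(=O)CCc1cc(O[Si](C)(C)C(C)(C)C)cc(C)c1OC(=O)C(C)(C)C | intermediate
8 | triethyl phosphonoacetate | CCOC(=O)CP(=O)(OCC)OCC | starting material
9 | ethyl (2E)-5-{5-[(tert-butyldimethylsilyl)oxy]-3-methyl-2-(pivaloyloxy)phenyl}-3-methylpent-2-enoate | CCOC(=O)/C=C(\C)CCc1cc(O[Si](C)(C)C(C)(C)C)cc(C)c1OC(=O)C(C)(C)C | intermediate
10 | 4-[(tert-butyldimethylsilyl)oxy]-2-[(3E)-5-hydroxy-3-methylpent-3-en-1-yl]-6-methylphenol | OC/C=C(\C)CCc1cc(O[Si](C)(C)C(C)(C)C)cc(C)c1O | intermediate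
11 | (2E)-5-{5-[(tert-butyldimethylsilyl)oxy]-2-hydroxy-3-methylphenyl}-3-methylpent-2-en-1-yl methyl carbonate | COC(=O)OC/C=C(\C)CCc1cc(O[Si](C)(C)C(C)(C)C)cc(C)c1O | intermediate
12 | (2S)-6-[(tert-butyldimethylsilyl)oxy]-2-ethenyl-2,8-dimethylchroman | C=C[C@]1(C)CCc2cc(O[Si](C)(C)C(C)(C)C)cc(C)c2O1 | intermediate
13 | 4-pentyn-1-ol | C#CCCCO | starting material
14 | dimethyl[(1E)-5-(dimethylalumanyloxy)-2-methylpent-1-en-1-yl]alumane | C[Al](C)/C=C(\C)CCCO[Al](C)C | intermediate
15 | (4E)-5-iodo-4-methylpent-4-en-1-ol | I/C=C(\C)CCCO | intermediate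
16 | (4E)-5-iodo-4-methylpent-4-enal | I/C=C(\C)CCC=O | intermediate
17 | ethyl 2-(triphenylphosphoranylidene)propanoate | CCOC(=O)C(C)=P(c1ccccc1)(c1ccccc1)c1ccccc1 | starting material
18 | ethyl (2E,6E)-7-iodo-2,6-dimethylhepta-2,6-dienoate | I/C=C(\C)CC/C=C(\C)C(=O)OCC | intermediate
19 | 9-{2-[(2R)-6-[(tert-butyldimethylsilyl)oxy]-2,8-dimethylchroman-2-yl]ethyl}-9-borabicyclo[3.3.1]nonane | B1(C2CCCC1CCC2)CC[C@]3(C)CCc4cc(O[Si](C)(C)C(C)(C)C)cc(C)c4O3 | intermediate
20 | ethyl (2E,6E)-9-{(2R)-6-[(tert-butyldimethylsilyl)oxy]-2,8-dimethylchroman-2-yl}-2,6-dimethylnona-2,6-dienoate | C/C(=C\CC[C@]1(C)CCc2cc(O[Si](C)(C)C(C)(C)C)cc(C)c2O1)CC/C=C(\C)C(=O)OCC | intermediate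
21 | (2E,6E)-9-[(2R)-6-hydroxy-2,8-dimethylchroman-2-yl]-2,6-dimethylnona-2,6-dienoic acid | C/C(=C\CC[C@]1(C)CCc2cc(O)cc(C)c2O1)CC/C=C(\C)C(=O)O | target

Total step count: 14. Longest linear sequence: 11 steps (steps 1–9, 13 and 14, from 2-methylhydroquinone); the iodide branch takes 3 steps (steps 10–12).

Steps most likely to fail

Step 9.
- Risk: the two diastereomeric allyl complexes may close at similar rates, so that enantioface selection stays incomplete. Proton loss from the allyl cation to a 1,3-diene may also drain material.
- Fallback: it sets out from 7 and comes back at 12, and it forms O1–C2 by oxidative oxypalladation instead of allyl ionisation. Wittig ethylidenation of 7 (EtPPh3Br, KN(SiMe3)2, THF, −78 °C → rt) gives the trisubstituted alkene pivalate F1 as an alkene mixture. iBu2AlH then frees the alkenylphenol F2.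
- F2 is cyclised in an enantioselective Wacker-type reaction with divalent palladium: Pd(OCOCF3)2, one enantiomer of 2,2'-bis(4-benzyl-4,5-dihydrooxazol-2-yl)-1,1'-binaphthyl, p-benzoquinone, MeOH, rt. The phenol adds to the methyl-bearing alkene carbon, and β-hydride elimination toward the terminal CH3 leaves the vinyl group of 12. This reaction type is known to accept alkene mixtures of such phenols.

Step 6.
- Risk: E selectivity in the olefination of the methyl ketone may be incomplete and the separation of the two enoates imperfect. Z material would then pass into step 9 and lower the enantiomeric purity.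
- Fallback: it sets out from 3 and comes back at 10, and it builds the trisubstituted alkene stereospecifically by cross-coupling. Methylenation of 3 (MePPh3Br, KOtBu, one extra equivalent for the phenol, THF, 0 °C) gives the vinylphenol F3.
- But-2-yn-1-ol is converted by syn hydrozirconation with Cp2Zr(H)Cl (zirconium at the methyl-bearing carbon) and iodinolysis into (2E)-3-iodobut-2-en-1-ol F4.
- F3 takes up two equivalents of 9-BBN-H to give the O,C-bis(9-BBN) adduct F5. Coupling of F5 with F4 (PdCl2(dppf)·CH2Cl2, aq. K3PO4, THF/DMF, rt) goes with retention and gives 10 directly. No enoate appears on this path, so no phenol masking is needed.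

Step 8.
- Risk: acylation of the phenol oxygen may compete and block the nucleophile of the key step.
- Fallback: it sets out from 10 and comes back at 11, and it replaces selective acylation by exhaustive acylation and selective release. Excess ClCO2Me with Et3N and DMAP gives the bis(methyl carbonate) F6.
- One equivalent of piperidine in THF at 0 °C then aminolyses only the aryl carbonate, whose aryloxide is by far the better leaving group. The allyl methyl carbonate and the silyl ether are left in place.

Further compounds
F1 | step 9 | 4-[(tert-butyldimethylsilyl)oxy]-2-methyl-6-(3-methylpent-3-en-1-yl)phenyl pivalate (E/Z mixture) | CC=C(C)CCc1cc(O[Si](C)(C)C(C)(C)C)cc(C)c1OC(=O)C(C)(C)C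
F2 | step 9 | 4-[(tert-butyldimethylsilyl)oxy]-2-methyl-6-(3-methylpent-3-en-1-yl)phenol (E/Z mixture) | CC=C(C)CCc1cc(O[Si](C)(C)C(C)(C)C)cc(C)c1O
F3 | step 6 | 4-[(tert-butyldimethylsilyl)oxy]-2-ethenyl-6-methylphenol | C=Cc1cc(O[Si](C)(C)C(C)(C)C)cc(C)c1O
F4 | step 6 | (2E)-3-iodobut-2-en-1-ol | OC/C=C(\C)I
F5 | step 6 | 9-{2-[2-(9-borabicyclo[3.3.1]nonan-9-yloxy)-5-[(tert-butyldimethylsilyl)oxy]-3-methylphenyl]ethyl}-9-borabicyclo[3.3.1]nonane | Cc1cc(O[Si](C)(C)C(C)(C)C)cc(CCB2C3CCCC2CCC3)c1OB1C2CCCC1CCC2
F6 | step 8 | (2E)-5-{5-[(tert-butyldimethylsilyl)oxy]-2-[(methoxycarbonyl)oxy]-3-methylphenyl}-3-methylpent-2-en-1-yl methyl carbonate | COC(=O)OC/C=C(\C)CCc1cc(O[Si](C)(C)C(C)(C)C)cc(C)c1OC(=O)OC
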